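At early times the beta flask climbs slowly and its first two readings go backwards, 4.4% and then 1.9% against a scatter of 1 percentage point, so I take its pace from the last reading, 10.1% at 30.0 min.

| flask | substrate | coupling partner | free catalyst | second catalyst | impurity | remark | time |
|---|---|---|---|---|---|---|---|
| beta | 0.10 M | 0.95 equiv | 1 mol% | 6.6 mol% | 1.1 mM | run made earlier |  |
| east | 0.20 M | 0.640 equiv | 1 mol% | 6.6 mol% | 1.7 mM |  | 50 min |
| west | 0.10 M | 0.950 equiv | 1 mol% | 6.6 mol% | 1.7 mM |  | 50 min |

beta run (percent of the substrate charged): time / min: product / % = 6.00: 4.4; 12.0: 1.9; 20.0: 6.0; 25.0: 7.7; 30.0: 10.1

(standard deviation of a reading: 1 percentage point)

- where the amount of substrate changes, what is given in equivalents or mol% on it follows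
- no earlier run changes the charge of free catalyst; that part of a forecast is a guess
- no earlier run changes the charge of second catalyst; that part of a forecast is a guess
- no earlier run changes the charge of impurity; that part of a forecast is a guess

- the flask that ends with the higher amount of product, in percent of the substrate charged, or "neither" when 2 percentage points or less lies between them (east / west / neither)
- final product, as a percentage of the substrate charged, in east
- final product, as a percentage of the substrate charged, in west

How much of that pace can I carry? No earlier run varies the second catalyst or the impurity, so I guess that the impurity takes second catalyst one for one, leaving c(second catalyst) = 5.50 mM in beta, and that the pace goes with this and with c(coupling partner). Dividing gives g, the coupling pace per unit of surviving second catalyst and of coupling partner, 6.44 M⁻² min⁻¹.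

What does g give at the charged amounts? West reaches 15.0% and east 47.4%, but these hold the coupling partner at its charge.

So what happens when the answer goes back in? In east, the limiting reagent is the coupling partner, and its mean level over the run falls with the product made, so a second round gives 29.9%. The rounds swing around the value that returns itself, 34.6%, and the same closing brings west to 13.9%. I therefore reckon that east ends higher than west by 21 points, far past the margin of 2 points.

The forecast, above both my numbers, says east, with 40% in east and 15% in west, and where I put the impurity on the second catalyst it assumes that “the impurity titrates that catalyst”, meaning the free catalyst.

The simulation gives 37.1% in east and 17.1% in west, so east ends higher.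

    substrate + free catalyst ⇌ free catalyst + intermediate (K = 2.30, k = 83.7 M⁻¹ min⁻¹)
    coupling partner + second catalyst + intermediate → second catalyst + product (k = 15.6 M⁻² min⁻¹)
    second catalyst + impurity → spent catalyst (k = 1180 M⁻¹ min⁻¹)

The gap between the two flasks is mainly due to the difference in c(substrate): east set back to the concentration of west stands at 11.9% instead of 37.1%. Carried to the neighbour of west with 26 mol% of second catalyst, g with the same closing gives 53.5%, and that flask stands at 48.6%.

The earlier runs and the new flask are calculated with made-up constants; the scatter is artificial.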